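The pitfall in these runs is to read a plateau as what was captured, when target may have been lost after it formed.

| setting | red | ochre | grey | flask |
|---|---|---|---|---|
| substrate | 0.050 M | 0.050 M | 0.075 M | 0.050 M |
| first nucleophile | 0.70 equiv | 1.6 equiv | 1.05 equiv | 1.05 equiv |
| second nucleophile | 1.05 equiv | 1.05 equiv | 1.05 equiv | 1.05 equiv |
| remark | run made earlier | run made earlier | run made earlier |  |
| time |  |  |  | 50 h |

| run | time / h | other capture product / % | target / % | substrate / % |
|---|---|---|---|---|
| red | 10.0 | 40.8 | 11.8 | 0.6 |
| red | 20.0 | 38.9 | 12.0 | 0 |
| red | 30.0 | 40.9 | 12.2 | 0 |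
| red | 40.0 | 40.4 | 12.2 | 0.4 |
| red | 48.0 | 40.1 | 12.4 | 0.1 |
| red | 60.0 | 38.5 | 11.8 | 0.6 |
| ochre | 10.0 | 22.2 | 16.9 | 0.3 |
| ochre | 20.0 | 21.8 | 17.4 | 0 |
| ochre | 30.0 | 21.8 | 17.3 | 0.1 |
| ochre | 40.0 | 22.9 | 18.0 | 0 |
| ochre | 48.0 | 22.0 | 17.3 | 0.5 |
| ochre | 60.0 | 21.7 | 18.5 | 0.3 |
| grey | 12.0 | 29.0 | 11.2 | 1.1 |
| grey | 25.0 | 28.2 | 10.6 | 0 |
| grey | 40.0 | 28.3 | 11.4 | 0.2 |
| grey | 50.0 | 29.7 | 10.1 | 0.1 |
| grey | 60.0 | 28.1 | 9.7 | 0.2 |

(scatter of a reading: 0.5 percentage points)

1. ratio of other capture product to target at 2.5 min
2. ratio of other capture product to target at 80 min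
3. ratio of other capture product to target at 50 h

The ledger follows the substrate through the grey run, whose nucleophiles are charged in equal equivalents, like the flask's.

1. Substrate is the limiting reagent in the grey run, with each nucleophile at 1.05 equiv, and it reads 0% at 25.0 h.

2. Means over the grey run credit other capture product with 28.7% and target with 10.6%.

3. The books stay open by 60.7%. My own reckoning enters this as a side product of substrate plus target, each unit holding two units of substrate, one of them formerly target. Gross target is then target plus 0.5 times the missing entry, 41.0%.

4. In each run, other capture product is divided by gross target, then by c(second nucleophile)/c(first nucleophile) as charged. Grey gives 0.700. Red gives 0.738 at a charge ratio of 1.50. Ochre gives 0.704 at 0.656. Their mean, 0.714, is an apparent selectivity factor: whole-run other capture product per gross target, divided by the nucleophile ratio as charged, with no correction for the use of either nucleophile during the run.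

5. As my estimate for the flask's early ratio, I take this factor times the flask's charge ratio. I therefore commit to 0.714 at 2.5 min, climbing afterwards towards the plateau.

The forecast gives 4, 2.4 and 2.05, on the ground that “early ratios exceed the plateau”. My early value lies below its plateau.

The flask gives 0.706, 1.78 and 2.02.

    first nucleophile + intermediate → target (k = 26.0 /M/s)
    second nucleophile + intermediate → other capture product (k = 17.0 /M/s)
    substrate + target → side product (k = 0.0200 /M/s)
    substrate ⇌ intermediate (K = 0.0790, k = 2.80 × 10⁻⁴ /s)

In the flask, target has a half-life of 0.19 h against substrate at its charged concentration, shorter than the 0.475 h by which half of the substrate's turnover into intermediate is done. The two steps run side by side, and at 50.0 h the flask holds side product 55.0%, counted double, beside target 14.9%. In the neighbouring flask with 0.260 equiv of first nucleophile, the factor times the charge ratio gives 2.88, and that flask stands at 2.86 at 2.5 min.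

The readings were generated by integration for an exercise; the scatter is artificial.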